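(The readings are simulated for substances that don't exist, noise included.)

The unit I counted in was the turnover of substrate, and I kept the books in fractions of the substrate charged, with substrate as limiting reagent against 2.00 equivalents of partner.

| flask | substrate | partner | remark | time |
|---|---|---|---|---|
| larch | 0.10 M (in portions, 2) | 0.10 M | run made earlier; portions every 3.0 min |  |
| maple | 0.10 M (in portions, 2) | 0.40 M | run made earlier; portions every 3.0 min |  |
| alder | 0.050 M (in portions, 2) | 0.20 M | run made earlier; portions every 3.0 min |  |
| Monday's | 0.10 M (in portions, 2) | 0.200 M | the portions of substrate follow each other after 3.0 min, the first at the start | 6.0 min |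
| Thursday's | 0.10 M | 0.200 M | everything together at the start | 6.0 min |

| run | time / min | target / % | substrate / % |
|---|---|---|---|
| larch | 0.250 | 0 | 48.0 |
| larch | 0.667 | 0.9 | 43.8 |
| larch | 1.33 | 0.6 | 38.3 |
| larch | 2.00 | 1.0 | 34.1 |
| larch | 3.00 | 1.7 | 28.4 |
| larch | 4.00 | 5.0 | 63.2 |
| maple | 0.250 | 0 | 47.4 |
| maple | 0.667 | 0 | 43.4 |
| maple | 1.33 | 2.1 | 38.2 |
| maple | 2.00 | 3.8 | 33.6 |
| maple | 3.00 | 8.7 | 27.9 |
| maple | 4.00 | 14.7 | 63.8 |
| alder | 0.250 | 0.2 | 47.1 |
| alder | 0.500 | 0 | 45.6 |
| alder | 1.00 | 0.4 | 40.7 |
| alder | 2.00 | 1.8 | 33.9 |
| alder | 4.00 | 8.5 | 63.6 |

(standard deviation of a reading: 0.5 percentage points)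

- steps under discussion: partner -> second intermediate; partner <-> dormant form; open intermediate + second intermediate -> target; substrate -> open intermediate; target <-> isomer of the product

- which of the two ends with the higher amount of target, in percent of the substrate charged ("neither" if they lie within 2 percentage points) (Monday's / Thursday's / neither)
- target at the end, in percent of the substrate charged, Monday's
- target at the end, in percent of the substrate charged, Thursday's

In larch, the first portion fell from 48.0% to 28.4% of the charge between 0.250 min and 3.00 min, which gave a loss constant of 0.191 min⁻¹. Alder, on half that charge, read 0.188 min⁻¹, so I took the loss as first order. The turnover count is that constant times the time a portion has spent in the flask: 1.15 for Thursday's charge. On Monday's, the first portion has the same count and the second 0.573.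

The first ledger entry is substrate left: 31.8% on Thursday's and 44.1% on Monday's. The second is substrate opened, 68.2% and 55.9%, so Thursday's opens more than Monday's. The third is the split of what opened. Alder, at the partner level of both flasks and with both its portions in, read 63.6% substrate and 8.5% target at 4.00 min, so 27.9% of its charge stood as open intermediate and isomer of the product together.

The forecast said Thursday's would end higher, with 20% (16% to 25%) for Monday's and 29% (22% to 37%) for Thursday's, holding that “Target appears with a lag that follows the accumulated open intermediate”. Against my opened shares, those targets closed the books with 35.9% on Monday's and 39.2% on Thursday's as open intermediate and isomer of the product.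

The flask gave 19.6% on Monday's and 25.3% on Thursday's, so Thursday's ended higher.

    partner → second intermediate (k = 0.280 min⁻¹)
    partner ⇌ dormant form (K = 4.00, k = 1.30 min⁻¹)
    open intermediate + second intermediate → target (k = 4.50 L mol⁻¹ min⁻¹)
    substrate → open intermediate (k = 0.200 min⁻¹)
    target ⇌ isomer of the product (K = 0.790, k = 0.110 min⁻¹)

The count had put substrate at 44.1% on Monday's, and 43% stood there; on Thursday's it had put 31.8%, and 30.1% stood there. Thursday's lead of 5.6 percentage points, against a margin of 2 points, comes from the way substrate goes in. In a neighbour of Thursday's with partner cut to 0.050 M, the same count 1.15, which puts substrate at 31.8%, met 30.1% of substrate, yet that flask held 60.7% as open intermediate and reached 7.65% of target.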